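**Retrosynthetic overview**

1. The target (rings A 5, B 8, C 6, D 5) ⇐ its (Z)-4,5-didehydro dienol by diimide reduction of the only disubstituted alkene.
2. Key disconnection: both bonds that the carbinol carbon C12 makes to C13 (closes ring C) and to C11 (closes ring B) ⇒ a seco diiodo methyl ester. The feature used: C12 is the one oxygen-bearing carbon common to rings B and C, and two of its three carbon neighbours are exocyclic to preformed rings (C13, the CH2 on ring D carbon C14; C11, the methyl-bearing alkene carbon on ring A carbon C10), so both can be delivered as carbanions to a carboxyl carbon on C2.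
3. Seco ester ⇐ Z-selective Wittig reaction (C4=C5) between a ring A phosphonium ylide and a ring D hydroxy-lactone (pseudo-acid).
4. Ring D half: (S)-limonene → cyclopentene carbaldehyde (ozonolysis, aldol) → [2,3]-Wittig–Still shift (quaternary C15) → three-component union with MeMgBr and a menthyloxy furanone (C3, then C2) → hydroboration (C14).
5. Ring A half: (R)-citronellene → enyne → zirconocene enyne cyclisation and iodinolysis (C6, alkene geometry). Ring order: D and A in separate fragments, then C and B together in the key step.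

Key step: step 21

Remark: locants are biogenetic (ring A = C6–C10, methyl on C7; ring B = C2–C6, C10–C12, methyls on C3 and C11; ring C = C1, C2, C12–C15; ring D = C14–C18, methyl on C15, isopropyl on C18; OH on C12); (S)-limonene, (R)-β-citronellene and (5R)-5-(l-menthyloxy)furan-2(5H)-one are assumed to be commercial.

**Route**

Step 1
Reactants: 1 (S)-limonene [(4S)-1-methyl-4-(prop-1-en-2-yl)cyclohex-1-ene]
Product: 2 (S)-p-menth-1-ene [(4S)-1-methyl-4-(propan-2-yl)cyclohex-1-ene]
Conditions: H2 (1 atm), RhCl(PPh3)3 (1 mol %), benzene–EtOH, rt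
Reagents that add atoms: none
Why: Homogeneous hydrogenation with RhCl(PPh3)3 should reduce the 1,1-disubstituted isopropenyl alkene much faster than the trisubstituted ring alkene; the stereocenter (future C18) is not touched.

Step 2
Reactants: 2 (S)-p-menth-1-ene
Product: 4 (3S)-6-oxo-3-(propan-2-yl)heptanal, via ozonide 3 (not isolated)
Conditions: O3, CH2Cl2, −78 °C; then Me2S, −78 °C → rt
Reagents that add atoms: ozone, [O-][O+]=O
Why: Ozonolysis with reductive work-up should cleave the only alkene to the keto aldehyde; the isopropyl-bearing center is β to the aldehyde and not enolisable.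

Step 3
Reactants: 4 (3S)-6-oxo-3-(propan-2-yl)heptanal
Product: 5 (5R)-2-methyl-5-(propan-2-yl)cyclopent-1-ene-1-carbaldehyde
Conditions: piperidine (0.2 equiv), AcOH (0.2 equiv), benzene, reflux (water removed)
Reagents that add atoms: none
Why: Amine-catalysed intramolecular aldol condensation: the enamine of the aldehyde attacks the methyl ketone to close the five-membered ring, and dehydration to the conjugated enal drives the reaction.

Step 4
Reactants: 5 (5R)-2-methyl-5-(propan-2-yl)cyclopent-1-ene-1-carbaldehyde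
Product: 6 [(5R)-2-methyl-5-(propan-2-yl)cyclopent-1-en-1-yl]methanol
Conditions: NaBH4, CeCl3·7H2O, MeOH, 0 °C
Reagents that add atoms: none
Why: Luche reduction should give clean 1,2-reduction of the enal to the allylic alcohol.

Step 5
Reactants: 6 [(5R)-2-methyl-5-(propan-2-yl)cyclopent-1-en-1-yl]methanol
Product: 7 tributyl({[(5R)-2-methyl-5-(propan-2-yl)cyclopent-1-en-1-yl]methoxy}methyl)stannane
Conditions: KH, Bu3SnCH2I, THF, 0 °C → rt
Reagents that add atoms: (iodomethyl)tributylstannane, CCCC[Sn](CCCC)(CCCC)CI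
Why: Williamson etherification of the primary allylic alkoxide with the reactive iodomethylstannane installs the carbon that becomes C1.

Step 6
Reactants: 7 tributyl stannylmethyl ether
Product: 9 [(1S,3R)-1-methyl-2-methylidene-3-(propan-2-yl)cyclopentyl]methanol, via lithiomethyl ether 8 (not isolated)
Conditions: n-BuLi, THF, −78 → −20 °C; aq. NH4Cl
Reagents that add atoms: none
Why: Wittig–Still [2,3]-sigmatropic rearrangement after tin–lithium exchange: the carbanion should add to the methyl-bearing alkene carbon on the ring face opposite the adjacent isopropyl group, setting quaternary C15 (CH2OH trans to isopropyl) and leaving the exocyclic methylene C14=C13.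

Step 7
Reactants: 9 [(1S,3R)-1-methyl-2-methylidene-3-(propan-2-yl)cyclopentyl]methanol
Product: 10 (1S,3R)-1-methyl-2-methylidene-3-(propan-2-yl)cyclopentane-1-carbaldehyde
Conditions: DMP (1,1,1-triacetoxy-1,1-dihydro-1,2-benziodoxol-3(1H)-one), NaHCO3, CH2Cl2, rt
Reagents that add atoms: none
Why: Dess–Martin oxidation of the neopentyl alcohol gives an aldehyde with no α-hydrogen, so it cannot epimerise or conjugate.

Step 8
Reactants: 11 (5R)-5-{[(1R,2S,5R)-5-methyl-2-(propan-2-yl)cyclohexyl]oxy}furan-2(5H)-one; 10 (1S,3R)-1-methyl-2-methylidene-3-(propan-2-yl)cyclopentane-1-carbaldehyde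
Product: 13 (3S,4R,5R)-3-{hydroxy[(1S,3R)-1-methyl-2-methylidene-3-(propan-2-yl)cyclopentyl]methyl}-4-methyl-5-(menthyloxy)oxolan-2-one (carbinol epimers), via bromomagnesium enolate 12 (not isolated)
Conditions: MeMgBr, CuBr·SMe2 (10 mol %), THF, −78 °C; then 10, −78 → −30 °C; aq. NH4Cl
Reagents that add atoms: methylmagnesium bromide, C[Mg]Br
Why: Copper-catalysed conjugate addition followed by aldol trapping (three components in one flask): methyl should add anti to the menthyloxy group (sets C3), and the enolate should attack the aldehyde anti to the new methyl; the carbinol configuration is erased in step 9.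

Step 9
Reactants: 13 aldol adduct
Product: 15 (4R,5R)-4-methyl-3-{[(1R,3R)-1-methyl-2-methylidene-3-(propan-2-yl)cyclopentyl]methylidene}-5-(menthyloxy)oxolan-2-one (E/Z mixture), via mesylate 14 (not isolated)
Conditions: MsCl, Et3N, DMAP (cat.), CH2Cl2, 0 °C; then DBU, rt
Reagents that add atoms: none
Why: Mesylation and E1cB elimination; the only β-hydrogen is the lactone α-hydrogen, so the alkylidene lactone is the only possible alkene.

Step 10
Reactants: 15 alkylidene lactone
Product: 17 (3R,4R,5R)-4-methyl-3-{[(1R,3R)-1-methyl-2-methylidene-3-(propan-2-yl)cyclopentyl]methyl}-5-(menthyloxy)oxolan-2-one, via cis lactone 16 (not isolated)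
Conditions: [(Ph3P)CuH]6 (0.4 equiv), H2O (2 equiv), benzene, rt; then DBU (0.2 equiv), toluene, 60 °C
Reagents that add atoms: none
Why: Copper hydride conjugate reduction should touch only the conjugated alkene and not the isolated methylene; base equilibration of the α-center then gives the all-trans lactone, which sets C2 trans to the C3 methyl.

Step 11
Reactants: 17 all-trans lactone
Product: 19 (3R,4R,5R)-3-{[(1R,2S,3R)-2-(hydroxymethyl)-1-methyl-3-(propan-2-yl)cyclopentyl]methyl}-4-methyl-5-(menthyloxy)oxolan-2-one, via alkylborane 18 (not isolated)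
Conditions: 9-BBN, THF, 0 → 40 °C; then 30% H2O2, aq. NaOAc, 0 °C → rt
Reagents that add atoms: hydrogen peroxide, OO
Why: Hydroboration–oxidation: 9-BBN should deliver hydrogen to C14 on the face opposite the isopropyl group and the angular methyl, so the new CH2OH (C13) is cis to isopropyl and trans to the lactone arm; buffered oxidation spares the lactone acetal.

Step 12
Reactants: 19 primary alcohol
Product: 20 (3R,4R,5R)-3-{[(1R,2S,3R)-2-(iodomethyl)-1-methyl-3-(propan-2-yl)cyclopentyl]methyl}-4-methyl-5-(menthyloxy)oxolan-2-one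
Conditions: I2, PPh3, imidazole, CH2Cl2, 0 °C → rt
Reagents that add atoms: iodine, II
Why: Appel-type iodination of the primary alcohol under buffered conditions that the acetal tolerates.

Step 13
Reactants: 20 iodo lactone
Product: 21 (3R,4R)-5-hydroxy-3-{[(1R,2S,3R)-2-(iodomethyl)-1-methyl-3-(propan-2-yl)cyclopentyl]methyl}-4-methyloxolan-2-one (anomers)
Conditions: 2 M HCl, THF, 50 °C
Reagents that add atoms: water, O
Why: Acid hydrolysis of the mixed acetal frees menthol and the pseudo-acid, which holds C12 at the acid level and C4 at the aldehyde level.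

Step 14
Reactants: 22 (R)-β-citronellene [(3R)-3,7-dimethylocta-1,6-diene]
Product: 24 (4R)-4-methylhex-5-enal, via ozonide 23 (not isolated)
Conditions: O3 (1.0 equiv), CH2Cl2, −78 °C; then Me2S
Reagents that add atoms: ozone, [O-][O+]=O
Why: Ozonolysis with one equivalent of ozone should cleave the electron-rich trisubstituted alkene before the vinyl group.

Step 15
Reactants: 24 (4R)-4-methylhex-5-enal
Product: 25 (3R)-7,7-dibromo-3-methylhepta-1,6-diene
Conditions: CBr4, PPh3, CH2Cl2, 0 °C
Reagents that add atoms: carbon tetrabromide, BrC(Br)(Br)Br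
Why: First stage of the Corey–Fuchs alkyne synthesis (dibromo-olefination of the aldehyde).

Step 16
Reactants: 25 (3R)-7,7-dibromo-3-methylhepta-1,6-diene
Product: 27 (3R)-3-methyloct-1-en-6-yne, via lithium acetylide 26 (not isolated)
Conditions: n-BuLi (2.1 equiv), THF, −78 → 0 °C; then MeI, −78 °C → rt
Reagents that add atoms: iodomethane, CI
Why: Second stage of the Corey–Fuchs sequence (exchange, rearrangement to the acetylide) with methylation in the same flask; the methyl becomes the C11 methyl.

Step 17
Reactants: 27 (3R)-3-methyloct-1-en-6-yne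
Product: 29 (1Z,2S,3R)-1-(1-iodoethylidene)-2-(iodomethyl)-3-methylcyclopentane, via zirconabicycle 28 (not isolated)
Conditions: Cp2ZrCl2, n-BuLi (2 equiv), THF, −78 °C → rt; then I2, 0 °C
Reagents that add atoms: iodine, II
Why: Zirconocene-mediated enyne cyclisation and iodinolysis of both C–Zr bonds: the allylic methyl should take the exo position so that C6 forms trans to it, and syn-carbometalation places zirconium (then iodine) cis to C6, which is the alkene geometry ring B needs.

Step 18
Reactants: 29 diiodide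
Product: 30 {[(1S,2R,5Z)-5-(1-iodoethylidene)-2-methylcyclopentyl]methyl}triphenylphosphonium iodide
Conditions: PPh3, MeCN, 80 °C
Reagents that add atoms: triphenylphosphine, c1ccc(cc1)P(c1ccccc1)c1ccccc1
Why: SN2 quaternisation occurs only at the primary sp3 iodide; the alkenyl iodide is inert to PPh3 without a metal catalyst.

Step 19
Reactants: 30 ring A phosphonium iodide; 21 ring D hydroxy-lactone
Product: 33 (2R,3S,4Z)-5-[(1R,2R,5Z)-5-(1-iodoethylidene)-2-methylcyclopentyl]-2-{[(1R,2S,3R)-2-(iodomethyl)-1-methyl-3-(propan-2-yl)cyclopentyl]methyl}-3-methylpent-4-enoic acid, via ylide 31 (not isolated), via sodium oxo-carboxylate 32 (not isolated)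
Conditions: 30, NaN(SiMe3)2 (1 equiv), THF, −78 °C; 21, NaN(SiMe3)2 (1 equiv), THF, −78 °C; mix, −78 → 0 °C; 1 M HCl
Reagents that add atoms: none
Why: Wittig olefination of the ring-opened aldehyde carboxylate with a non-stabilised ylide under lithium-free conditions should give the (Z)-C4=C5 alkene; the low temperature protects the α-methyl aldehyde center (C3) and both iodides.

Step 20
Reactants: 33 seco acid
Product: 34 methyl (2R,3S,4Z)-5-[(1R,2R,5Z)-5-(1-iodoethylidene)-2-methylcyclopentyl]-2-{[(1R,2S,3R)-2-(iodomethyl)-1-methyl-3-(propan-2-yl)cyclopentyl]methyl}-3-methylpent-4-enoate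
Conditions: TMSCHN2, MeOH–toluene, 0 °C
Reagents that add atoms: (trimethylsilyl)diazomethane, C[Si](C)(C)C=[N+]=[N-]
Why: Esterification with a diazoalkane is neutral, so neither C2 (α to the carboxyl) nor the iodides are at risk.

Step 21
Reactants: 34 seco diiodo methyl ester
Product: 37 (Z)-4,5-didehydro derivative of the target (tetracyclic dienol), via dilithio ester 35 (not isolated), via lithio ketone 36 (not isolated)
Conditions: t-BuLi (4.1 equiv), pentane–Et2O (3:2), 0.005 M, −78 → −20 °C; aq. NH4Cl
Reagents that add atoms: none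
Why: Proposed new method: t-BuLi should exchange both C–I bonds faster than it adds to the ester; the primary alkyllithium (C13) then acylates the ester carbon C12 by 6-exo-trig attack with loss of LiOMe (ring C, a trans-fused hydrindanone), and the alkenyllithium (C11) adds 1,2 to the new ketone by 8-exo-trig attack (ring B). If the alkenyllithium acylates first, the alkyllithium closes ring C on the resulting enone through the same C12–C13 bond and the same product results. The closest known reaction types are the Parham-type cyclative acylation of organolithiums made by halogen–lithium exchange, the SmI2-promoted sequential nucleophilic acyl substitution/Barbier cyclisation of dihalo esters, and intramolecular alkenyllithium–ketone additions; a mixed alkyl/alkenyl dilithio ester closing a six- and an eight-membered ring at one carbon has not been described. The only new stereocenter, C12, is set in the second addition: the C2 side chain is equatorial on the chair cyclohexanone, and the tethered, fully substituted alkenyl carbon should attack along the equatorial trajectory (the axial one meets the axial hydrogens on C14 and C1), giving the trans B/C fusion with axial OH. The step needs exchange before addition (secured by the rate of iodine–lithium exchange at −78 °C), cyclisation before intermolecular attack (secured by high dilution and by the two Z alkenes, C4=C5 and C10=C11, which remove rotors from the eight-membered closure), and retention at C2 and at the alkenyl carbon (secured by low temperature and stereoretentive exchange).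

Step 22
Reactants: 37 tetracyclic dienol
Product: 38 target
Conditions: TsNHNH2, NaOAc, DME–H2O, 85 °C
Reagents that add atoms: none
Why: Diimide reduction should saturate the cis-disubstituted C4=C5 alkene and leave the tetrasubstituted C10=C11 alkene and the tertiary allylic alcohol untouched; no stereocenter is formed or disturbed.

**Compound list**

1 | (S)-limonene | CC1=CC[C@H](CC1)C(C)=C | starting material
2 | (4S)-1-methyl-4-(propan-2-yl)cyclohex-1-ene | CC1=CC[C@H](CC1)C(C)C | intermediate
3 | secondary ozonide of 2 (1,2,4-trioxolane across the former alkene) | CC12CC[C@H](C(C)C)CC(OO1)O2 | intermediate (not isolated)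
4 | (3S)-6-oxo-3-(propan-2-yl)heptanal | O=CC[C@@H](C(C)C)CCC(C)=O | intermediate
5 | (5R)-2-methyl-5-(propan-2-yl)cyclopent-1-ene-1-carbaldehyde | O=CC1=C(C)CC[C@@H]1C(C)C | intermediate
6 | [(5R)-2-methyl-5-(propan-2-yl)cyclopent-1-en-1-yl]methanol | OCC1=C(C)CC[C@@H]1C(C)C | intermediate
7 | tributyl({[(5R)-2-methyl-5-(propan-2-yl)cyclopent-1-en-1-yl]methoxy}methyl)stannane | CCCC[Sn](CCCC)(CCCC)COCC1=C(C)CC[C@@H]1C(C)C | intermediate
8 | ({[(5R)-2-methyl-5-(propan-2-yl)cyclopent-1-en-1-yl]methoxy}methyl)lithium | [Li]COCC1=C(C)CC[C@@H]1C(C)C | intermediate (not isolated)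
9 | [(1S,3R)-1-methyl-2-methylidene-3-(propan-2-yl)cyclopentyl]methanol | OC[C@@]1(C)CC[C@H](C(C)C)C1=C | intermediate
10 | (1S,3R)-1-methyl-2-methylidene-3-(propan-2-yl)cyclopentane-1-carbaldehyde | O=C[C@@]1(C)CC[C@H](C(C)C)C1=C | intermediate
11 | (5R)-5-{[(1R,2S,5R)-5-methyl-2-(propan-2-yl)cyclohexyl]oxy}furan-2(5H)-one | O=C1O[C@@H](O[C@@H]2C[C@H](C)CC[C@H]2C(C)C)C=C1 | starting material
12 | bromomagnesium enolate of (4R,5R)-4-methyl-5-(menthyloxy)oxolan-2-one | Br[Mg]OC1=C[C@@H](C)[C@H](O[C@@H]2C[C@H](C)CC[C@H]2C(C)C)O1 | intermediate (not isolated)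
13 | (3S,4R,5R)-3-{hydroxy[(1S,3R)-1-methyl-2-methylidene-3-(propan-2-yl)cyclopentyl]methyl}-4-methyl-5-(menthyloxy)oxolan-2-one, carbinol epimers | O=C1O[C@@H](O[C@@H]2C[C@H](C)CC[C@H]2C(C)C)[C@H](C)[C@H]1C(O)[C@@]3(C)CC[C@H](C(C)C)C3=C | intermediate
14 | methanesulfonate of 13 | O=C1O[C@@H](O[C@@H]2C[C@H](C)CC[C@H]2C(C)C)[C@H](C)[C@H]1C(OS(C)(=O)=O)[C@@]3(C)CC[C@H](C(C)C)C3=C | intermediate (not isolated)
15 | (4R,5R)-4-methyl-3-{[(1R,3R)-1-methyl-2-methylidene-3-(propan-2-yl)cyclopentyl]methylidene}-5-(menthyloxy)oxolan-2-one, E/Z mixture | O=C1O[C@@H](O[C@@H]2C[C@H](C)CC[C@H]2C(C)C)[C@H](C)C1=C[C@@]3(C)CC[C@H](C(C)C)C3=C | intermediate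
16 | (3S,4R,5R) epimer of 17 (3,4-cis lactone) | O=C1O[C@@H](O[C@@H]2C[C@H](C)CC[C@H]2C(C)C)[C@H](C)[C@@H]1C[C@@]3(C)CC[C@H](C(C)C)C3=C | intermediate (not isolated)
17 | (3R,4R,5R)-4-methyl-3-{[(1R,3R)-1-methyl-2-methylidene-3-(propan-2-yl)cyclopentyl]methyl}-5-(menthyloxy)oxolan-2-one | O=C1O[C@@H](O[C@@H]2C[C@H](C)CC[C@H]2C(C)C)[C@H](C)[C@H]1C[C@@]3(C)CC[C@H](C(C)C)C3=C | intermediate
18 | B-alkyl-9-borabicyclo[3.3.1]nonane from 17 (boron on the new CH2) | O=C1O[C@@H](O[C@@H]2C[C@H](C)CC[C@H]2C(C)C)[C@H](C)[C@H]1C[C@@]3(C)CC[C@H](C(C)C)[C@@H]3CB4C5CCCC4CCC5 | intermediate (not isolated)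
19 | (3R,4R,5R)-3-{[(1R,2S,3R)-2-(hydroxymethyl)-1-methyl-3-(propan-2-yl)cyclopentyl]methyl}-4-methyl-5-(menthyloxy)oxolan-2-one | O=C1O[C@@H](O[C@@H]2C[C@H](C)CC[C@H]2C(C)C)[C@H](C)[C@H]1C[C@@]3(C)CC[C@H](C(C)C)[C@@H]3CO | intermediate
20 | (3R,4R,5R)-3-{[(1R,2S,3R)-2-(iodomethyl)-1-methyl-3-(propan-2-yl)cyclopentyl]methyl}-4-methyl-5-(menthyloxy)oxolan-2-one | O=C1O[C@@H](O[C@@H]2C[C@H](C)CC[C@H]2C(C)C)[C@H](C)[C@H]1C[C@@]3(C)CC[C@H](C(C)C)[C@@H]3CI | intermediate
21 | (3R,4R)-5-hydroxy-3-{[(1R,2S,3R)-2-(iodomethyl)-1-methyl-3-(propan-2-yl)cyclopentyl]methyl}-4-methyloxolan-2-one, anomers | O=C1OC(O)[C@H](C)[C@H]1C[C@@]2(C)CC[C@H](C(C)C)[C@@H]2CI | intermediate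
22 | (3R)-3,7-dimethylocta-1,6-diene | C=C[C@H](C)CCC=C(C)C | starting material
23 | secondary ozonide of 22 (at the trisubstituted alkene) | C=C[C@H](C)CCC1OOC(C)(C)O1 | intermediate (not isolated)
24 | (4R)-4-methylhex-5-enal | C=C[C@H](C)CCC=O | intermediate
25 | (3R)-7,7-dibromo-3-methylhepta-1,6-diene | C=C[C@H](C)CCC=C(Br)Br | intermediate
26 | [(5R)-5-methylhept-6-en-1-yn-1-yl]lithium | C=C[C@H](C)CCC#C[Li] | intermediate (not isolated)
27 | (3R)-3-methyloct-1-en-6-yne | C=C[C@H](C)CCC#CC | intermediate
28 | zirconabicycle (Cp2Zr bridging C5 and C11 of the new ring A) | C/C1=C2\CC[C@@H](C)[C@@H]2C[Zr+2]1.c1cc[cH-]c1.c1cc[cH-]c1 | intermediate (not isolated)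
29 | (1Z,2S,3R)-1-(1-iodoethylidene)-2-(iodomethyl)-3-methylcyclopentane | C/C(I)=C1\CC[C@@H](C)[C@@H]1CI | intermediate
30 | {[(1S,2R,5Z)-5-(1-iodoethylidene)-2-methylcyclopentyl]methyl}triphenylphosphonium iodide | C/C(I)=C1\CC[C@@H](C)[C@@H]1C[P+](c2ccccc2)(c3ccccc3)c4ccccc4.[I-] | intermediate
31 | phosphonium ylide of 30 | C/C(I)=C1\CC[C@@H](C)[C@@H]1C=P(c2ccccc2)(c3ccccc3)c4ccccc4 | intermediate (not isolated)
32 | sodium (2R,3R)-2-{[(1R,2S,3R)-2-(iodomethyl)-1-methyl-3-(propan-2-yl)cyclopentyl]methyl}-3-methyl-4-oxobutanoate | [Na+].[O-]C(=O)[C@H](C[C@@]1(C)CC[C@H](C(C)C)[C@@H]1CI)[C@@H](C)C=O | intermediate (not isolated)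
33 | (2R,3S,4Z)-5-[(1R,2R,5Z)-5-(1-iodoethylidene)-2-methylcyclopentyl]-2-{[(1R,2S,3R)-2-(iodomethyl)-1-methyl-3-(propan-2-yl)cyclopentyl]methyl}-3-methylpent-4-enoic acid | C/C(I)=C1\CC[C@@H](C)[C@@H]1/C=C\[C@H](C)[C@@H](C[C@@]2(C)CC[C@H](C(C)C)[C@@H]2CI)C(O)=O | intermediate
34 | methyl ester of 33 | C/C(I)=C1\CC[C@@H](C)[C@@H]1/C=C\[C@H](C)[C@@H](C[C@@]2(C)CC[C@H](C(C)C)[C@@H]2CI)C(=O)OC | intermediate
35 | dilithio ester (lithium on C13 and on C11) | C/C([Li])=C1\CC[C@@H](C)[C@@H]1/C=C\[C@H](C)[C@@H](C[C@@]2(C)CC[C@H](C(C)C)[C@@H]2C[Li])C(=O)OC | intermediate (not isolated)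
36 | lithio ketone (ring C closed as trans-fused hydrindanone, lithium on C11) | C/C([Li])=C1\CC[C@@H](C)[C@@H]1/C=C\[C@H](C)[C@H]1C[C@@]2(C)CC[C@H](C(C)C)[C@@H]2CC1=O | intermediate (not isolated)
37 | (Z)-4,5-didehydro derivative of the target | C/C1=C2\CC[C@@H](C)[C@@H]2/C=C\[C@H](C)[C@H]2C[C@@]3(C)CC[C@H](C(C)C)[C@@H]3C[C@]12O | intermediate
38 | target | C/C1=C2\CC[C@@H](C)[C@@H]2CC[C@H](C)[C@H]2C[C@@]3(C)CC[C@H](C(C)C)[C@@H]3C[C@]12O | target

**Summary and risks**

Total step count: 22. Longest linear sequence: 17 steps (steps 1–13, then 19–22).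

Steps most likely to fail:

1. Step 21 (Proposed new method). The transient ketone may be enolised by the alkenyllithium, or intermolecular addition may compete, so that ring B does not close. Fallback with known chemistry, setting out from ester 34: SmI2 with catalytic Fe(dbm)3 in THF (intramolecular nucleophilic acyl substitution of the alkyl iodide on the ester) should close ring C alone and give the keto alkenyl iodide F1, which can be purified and equilibrated at C2. An intramolecular Nozaki–Hiyama–Kishi addition to the ketone (CrCl2, catalytic NiCl2, DMSO) should then close ring B and come back to the route at dienol 37.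

2. Step 6. After tin–lithium exchange the hindered carbanion may undergo a [1,2]-shift or be protonated before it reaches the tetrasubstituted alkene, and facial control may be incomplete. Fallback, setting out from allylic alcohol 6: heating with N,N-dimethylformamide dimethyl acetal in xylene (Büchi [2,3]-rearrangement of the alkoxy(dimethylamino)carbene, no strong base and no tin) should give the N,N-dimethyl amide F2. Partial reduction with Cp2Zr(H)Cl in THF comes back to the route at aldehyde 10.

3. Step 8. The magnesium enolate may add sluggishly or reversibly (retro-aldol) to the hindered neopentyl aldehyde. Fallback, setting out from furanone 11: MeMgBr with catalytic CuBr·SMe2 and protonation gives the trans methyl lactone F3. LDA (2 equiv) and ClP(O)(OEt)2 (enol phosphate to phosphonate 1,3-shift) give the α-phosphono lactone F4. A Horner–Wadsworth–Emmons reaction of F4 with aldehyde 10 (NaH, THF) comes back to the route at alkylidene lactone 15, without the aldol adduct and the elimination.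

Further compounds
F1 | step 21 | keto alkenyl iodide (ring C closed, trans-fused hydrindanone; (Z)-alkenyl iodide intact) | C/C(I)=C1\CC[C@@H](C)[C@@H]1/C=C\[C@H](C)[C@H]1C[C@@]2(C)CC[C@H](C(C)C)[C@@H]2CC1=O
F2 | step 6 | (1S,3R)-N,N,1-trimethyl-2-methylidene-3-(propan-2-yl)cyclopentane-1-carboxamide | CN(C)C(=O)[C@@]1(C)CC[C@H](C(C)C)C1=C
F3 | step 8 | (4R,5R)-4-methyl-5-(menthyloxy)oxolan-2-one | O=C1O[C@@H](O[C@@H]2C[C@H](C)CC[C@H]2C(C)C)[C@H](C)C1
F4 | step 8 | diethyl [(4S,5R)-4-methyl-5-(menthyloxy)-2-oxooxolan-3-yl]phosphonate | O=C1O[C@@H](O[C@@H]2C[C@H](C)CC[C@H]2C(C)C)[C@H](C)C1P(=O)(OCC)OCC
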